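## Retrosynthetic overview

1. The target is a (2S)-flavanone. Rings A and B are bought as arenes; the only ring to build is the pyranone ring C, and it is closed last but one, in step 10.
2. Key disconnection C2–C3: a chiral dirhodium carbenoid at C3 (from an α-diazoketone) inserts into a benzylic ether C–H at C2 of an achiral aryl benzyl ether, making ring C, the C2–C3 bond and the only stereocentre in one operation.
3. Enabling feature: C2 lies between ring oxygen O1 and ring B carbon C1', para to the 4'-methoxy group. In the open precursor it is an ArO–CH2–Ar' methylene, activated by the oxygen and by the electron-rich arene, and six atoms from C3 through C4, C4a, C8a and O1.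
4. O1–C2 comes from a Mitsunobu etherification. The 6-prenyl group comes from an aromatic Claisen rearrangement of a 5-O-(1,1-dimethylallyl) ether, which also tells the two ring A oxygens apart. The 2'-geranyl group comes from aryllithium/copper allylation.
5. The C3 diazo group is put on the acetyl group by detrifluoroacetylative diazo transfer; acid removes the two phenol protecting groups at the end.

Key step: step 10

Assumption: the sense of induction of the dirhodium catalyst at C2 cannot be assigned with certainty beforehand; a pilot run shows which enantiomer of Rh2(PTTL)4 leads to 2S.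

Abbreviations in names: geranyl = (2E)-3,7-dimethylocta-2,6-dien-1-yl; prenyl = 3-methylbut-2-en-1-yl; MOM = methoxymethyl; TBS = tert-butyldimethylsilyl.

## Route

Step 1
Reactants: 1 2-bromo-3-hydroxy-4-methoxybenzaldehyde (2-bromoisovanillin)
Product: 2 2-bromo-4-methoxy-3-(methoxymethoxy)benzaldehyde
Conditions: MOMCl, i-Pr2NEt, CH2Cl2, 0 °C → rt
Reagents that add atoms: chloromethyl methyl ether (MOMCl), COCCl
Why: O-alkylation of the phenoxide gives a MOM acetal that survives the organolithium step, and no silyl group sits ortho to the future carbanion, so no retro-Brook shift can occur.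

Step 2
Reactants: 2 2-bromo-4-methoxy-3-(methoxymethoxy)benzaldehyde
Product: 3 [2-bromo-4-methoxy-3-(methoxymethoxy)phenyl]methanol
Conditions: NaBH4, MeOH, 0 °C
Reagents that add atoms: none
Why: Borohydride reduction of the aryl aldehyde to the benzylic alcohol should leave the aryl bromide and the acetal untouched.

Step 3
Reactants: 3 [2-bromo-4-methoxy-3-(methoxymethoxy)phenyl]methanol; 4 geranyl bromide
Product: 6 [2-geranyl-4-methoxy-3-(methoxymethoxy)phenyl]methanol, via dilithio aryl alkoxide 5 (not isolated)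
Conditions: n-BuLi (2.2 equiv), THF, −78 °C; then CuBr·SMe2 (10 mol%), 4, −78 → 0 °C
Reagents that add atoms: n-butyllithium, [Li]CCCC (its lithium stays only in intermediate 5)
Why: O–H deprotonation and bromine–lithium exchange give an aryllithium held between OMOM and CH2OLi, and copper-catalysed allylic substitution at the primary carbon of geranyl bromide (SN2 rather than SN2′) should attach the chain with its E olefin unchanged.

Step 4
Reactants: 7 1-(2,6-dihydroxy-4-methoxyphenyl)ethan-1-one; 8 3-chloro-3-methylbut-1-yne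
Product: 9 1-{2-hydroxy-4-methoxy-6-[(2-methylbut-3-yn-2-yl)oxy]phenyl}ethan-1-one
Conditions: 8 (1.2 equiv), DBU, CuCl2·2H2O (1 mol%), MeCN, 0 °C → rt
Reagents that add atoms: none
Why: Copper-catalysed propargylic etherification of a phenol by the tertiary chloride should stop at the mono-ether, because the second hydroxyl stays locked in the hydrogen bond to the ketone; this differentiates the two ring A oxygens.

Step 5
Reactants: 9 1-{2-hydroxy-4-methoxy-6-[(2-methylbut-3-yn-2-yl)oxy]phenyl}ethan-1-one
Product: 10 1-{2-hydroxy-4-methoxy-6-[(2-methylbut-3-en-2-yl)oxy]phenyl}ethan-1-one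
Conditions: H2 (1 atm), Pd/CaCO3 poisoned with Pb(OAc)2 (Lindlar catalyst), quinoline, EtOAc, rt
Reagents that add atoms: none
Why: Lindlar semihydrogenation of the terminal alkyne should stop at the vinyl group and give the 1,1-dimethylallyl aryl ether.

Step 6
Reactants: 10 1-{2-hydroxy-4-methoxy-6-[(2-methylbut-3-en-2-yl)oxy]phenyl}ethan-1-one; 6 [2-geranyl-4-methoxy-3-(methoxymethoxy)phenyl]methanol
Product: 11 1-{2-{[2-geranyl-4-methoxy-3-(methoxymethoxy)phenyl]methoxy}-4-methoxy-6-[(2-methylbut-3-en-2-yl)oxy]phenyl}ethan-1-one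
Conditions: PPh3, DIAD, THF, 0 °C → rt
Reagents that add atoms: none
Why: In this Mitsunobu etherification the acidic ortho-acyl phenol attacks the alkoxyphosphonium ion of the primary benzylic alcohol, forming the O1–C2 bond under neutral conditions that spare the tertiary allyl ether, the acetal and the olefins.

Step 7
Reactants: 11 1-{2-{[2-geranyl-4-methoxy-3-(methoxymethoxy)phenyl]methoxy}-4-methoxy-6-[(2-methylbut-3-en-2-yl)oxy]phenyl}ethan-1-one
Product: 12 1-{6-{[2-geranyl-4-methoxy-3-(methoxymethoxy)phenyl]methoxy}-2-hydroxy-4-methoxy-3-prenylphenyl}ethan-1-one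
Conditions: PhNEt2, 130 °C
Reagents that add atoms: none
Why: The aromatic Claisen rearrangement ([3,3]) of the 1,1-dimethylallyl ether delivers the allyl unit with allylic inversion to the only free ortho carbon, giving the normal prenyl group at the future C6 and freeing the hydrogen-bonded phenol.

Step 8
Reactants: 12 1-{6-{[2-geranyl-4-methoxy-3-(methoxymethoxy)phenyl]methoxy}-2-hydroxy-4-methoxy-3-prenylphenyl}ethan-1-one
Product: 13 1-{2-[(tert-butyldimethylsilyl)oxy]-6-{[2-geranyl-4-methoxy-3-(methoxymethoxy)phenyl]methoxy}-4-methoxy-3-prenylphenyl}ethan-1-one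
Conditions: TBSOTf, 2,6-lutidine, CH2Cl2, −78 → 0 °C
Reagents that add atoms: tert-butyldimethylsilyl triflate (TBSOTf), CC(C)(C)[Si](C)(C)OS(=O)(=O)C(F)(F)F
Why: The silyl triflate should silylate the hindered, hydrogen-bonded phenol; the bulky silyl ether removes the O–H and shields O5 for the carbenoid step.

Step 9
Reactants: 13 1-{2-[(tert-butyldimethylsilyl)oxy]-6-{[2-geranyl-4-methoxy-3-(methoxymethoxy)phenyl]methoxy}-4-methoxy-3-prenylphenyl}ethan-1-one
Product: 16 2-diazo-1-{2-[(tert-butyldimethylsilyl)oxy]-6-{[2-geranyl-4-methoxy-3-(methoxymethoxy)phenyl]methoxy}-4-methoxy-3-prenylphenyl}ethan-1-one, via lithium enolate 14 (not isolated), via trifluoroacetyl diketone 15 (not isolated)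
Conditions: LiHMDS, THF, −78 °C; CF3CO2CH2CF3, −78 °C; then p-ABSA, Et3N, H2O (1 equiv), MeCN, rt
Reagents that add atoms: lithium hexamethyldisilazide, [Li]N([Si](C)(C)C)[Si](C)(C)C (lithium only in 14); 2,2,2-trifluoroethyl trifluoroacetate, O=C(OCC(F)(F)F)C(F)(F)F (trifluoroacetyl only in 15); 4-acetamidobenzenesulfonyl azide (p-ABSA), CC(=O)Nc1ccc(cc1)S(=O)(=O)N=[N+]=[N-] (N2 in 16)
Why: In this detrifluoroacetylative diazo transfer the kinetic methyl ketone enolate is trifluoroacetylated, and the activated 1,3-diketone takes the diazo group from the sulfonyl azide while losing the trifluoroacetyl group as the N-sulfonyl amide, which should give the terminal α-diazoketone with all other groups intact.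

Step 10
Reactants: 16 2-diazo-1-{2-[(tert-butyldimethylsilyl)oxy]-6-{[2-geranyl-4-methoxy-3-(methoxymethoxy)phenyl]methoxy}-4-methoxy-3-prenylphenyl}ethan-1-one
Product: 17 (2S)-5-[(tert-butyldimethylsilyl)oxy]-2-[2-geranyl-4-methoxy-3-(methoxymethoxy)phenyl]-7-methoxy-6-prenyl-2,3-dihydro-4H-chromen-4-one
Conditions: Rh2(PTTL)4 (1 mol%, enantiomer giving the 2S-flavanone), CH2Cl2, 0 °C → rt, slow addition of 16 (syringe pump, high dilution)
Reagents that add atoms: none
Why: The chiral dirhodium tetracarboxylate expels N2 from 16 to give an electrophilic rhodium carbenoid at C3, which inserts into one of the two enantiotopic C–H bonds of the O1–CH2–Ar' methylene through a three-centre transition state with hydride-transfer character, forming the C2–C3 bond and releasing the catalyst. The closest known reaction type is the dirhodium-carboxylate-catalysed intramolecular C–H insertion of ortho-alkoxyaryl α-diazoketones into the ether methylene to give chroman-4-ones, including enantioselective versions with chiral carboxylate ligands. Ring C closes as a six-membered ring by formal 1,6 C–H insertion through the cyclic array C3–C4–C4a–C8a–O1–C2. C2 is the only new stereocentre and is under catalyst control, since the substrate is achiral and the phthalimido walls of the tert-leucinate ligands decide which benzylic hydrogen meets the carbenoid. The step needs C–H insertion to win over oxonium ylide formation at O1 or O5 followed by 1,2-shift, O–H insertion, cyclopropanation and carbene dimerisation; this is secured because the reacting C–H is activated twice (alpha to O1 and benzylic to the para-methoxyphenyl ring, which stabilises the developing positive charge), O1 is a weakly nucleophilic vinylogous ester oxygen, O5 carries a bulky silyl group and no free hydroxyl is present. The 6-prenyl olefin is meta to the acyl carbon and cannot reach the carbenoid, the geranyl olefins could do so only through rings of ten or more atoms, and slow addition at high dilution suppresses bimolecular paths.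

Step 11
Reactants: 17 (2S)-5-[(tert-butyldimethylsilyl)oxy]-2-[2-geranyl-4-methoxy-3-(methoxymethoxy)phenyl]-7-methoxy-6-prenyl-2,3-dihydro-4H-chromen-4-one
Product: 18 (2S)-5-hydroxy-2-(2-geranyl-3-hydroxy-4-methoxyphenyl)-7-methoxy-6-prenyl-2,3-dihydro-4H-chromen-4-one (target)
Conditions: aq. 3 M HCl, MeOH, 40 °C
Reagents that add atoms: none
Why: Acid-catalysed acetal exchange removes the MOM group and solvolysis removes the peri-carbonyl aryl silyl ether, and the acidic medium avoids the base-induced retro-oxa-Michael ring opening by which 5-hydroxyflavanones racemise, so C2 should stay intact.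

## Compound list

1 | 2-bromo-3-hydroxy-4-methoxybenzaldehyde | COc1ccc(C=O)c(Br)c1O | starting material
2 | 2-bromo-4-methoxy-3-(methoxymethoxy)benzaldehyde | COc1ccc(C=O)c(Br)c1OCOC | intermediate
3 | [2-bromo-4-methoxy-3-(methoxymethoxy)phenyl]methanol | COc1ccc(CO)c(Br)c1OCOC | intermediate
4 | geranyl bromide, (2E)-1-bromo-3,7-dimethylocta-2,6-diene | BrC/C=C(\C)CCC=C(C)C | starting material
5 | lithium [2-lithio-4-methoxy-3-(methoxymethoxy)phenyl]methanolate | [Li]OCc1ccc(OC)c(OCOC)c1[Li] | intermediate
6 | [2-geranyl-4-methoxy-3-(methoxymethoxy)phenyl]methanol | COc1ccc(CO)c(C/C=C(\C)CCC=C(C)C)c1OCOC | intermediate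
7 | 1-(2,6-dihydroxy-4-methoxyphenyl)ethan-1-one | CC(=O)c1c(O)cc(OC)cc1O | starting material
8 | 3-chloro-3-methylbut-1-yne | C#CC(C)(C)Cl | starting material
9 | 1-{2-hydroxy-4-methoxy-6-[(2-methylbut-3-yn-2-yl)oxy]phenyl}ethan-1-one | CC(=O)c1c(O)cc(OC)cc1OC(C)(C)C#C | intermediate
10 | 1-{2-hydroxy-4-methoxy-6-[(2-methylbut-3-en-2-yl)oxy]phenyl}ethan-1-one | CC(=O)c1c(O)cc(OC)cc1OC(C)(C)C=C | intermediate
11 | 1-{2-{[2-geranyl-4-methoxy-3-(methoxymethoxy)phenyl]methoxy}-4-methoxy-6-[(2-methylbut-3-en-2-yl)oxy]phenyl}ethan-1-one | CC(=O)c1c(OCc2ccc(OC)c(OCOC)c2C/C=C(\C)CCC=C(C)C)cc(OC)cc1OC(C)(C)C=C | intermediate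
12 | 1-{6-{[2-geranyl-4-methoxy-3-(methoxymethoxy)phenyl]methoxy}-2-hydroxy-4-methoxy-3-prenylphenyl}ethan-1-one | CC(=O)c1c(OCc2ccc(OC)c(OCOC)c2C/C=C(\C)CCC=C(C)C)cc(OC)c(CC=C(C)C)c1O | intermediate
13 | 1-{2-[(tert-butyldimethylsilyl)oxy]-6-{[2-geranyl-4-methoxy-3-(methoxymethoxy)phenyl]methoxy}-4-methoxy-3-prenylphenyl}ethan-1-one | CC(=O)c1c(OCc2ccc(OC)c(OCOC)c2C/C=C(\C)CCC=C(C)C)cc(OC)c(CC=C(C)C)c1O[Si](C)(C)C(C)(C)C | intermediate
14 | lithium enolate of 13 (lithium 1-arylethen-1-olate) | [Li]OC(=C)c1c(OCc2ccc(OC)c(OCOC)c2C/C=C(\C)CCC=C(C)C)cc(OC)c(CC=C(C)C)c1O[Si](C)(C)C(C)(C)C | intermediate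
15 | 4,4,4-trifluoro-1-{2-[(tert-butyldimethylsilyl)oxy]-6-{[2-geranyl-4-methoxy-3-(methoxymethoxy)phenyl]methoxy}-4-methoxy-3-prenylphenyl}butane-1,3-dione | O=C(CC(=O)C(F)(F)F)c1c(OCc2ccc(OC)c(OCOC)c2C/C=C(\C)CCC=C(C)C)cc(OC)c(CC=C(C)C)c1O[Si](C)(C)C(C)(C)C | intermediate
16 | 2-diazo-1-{2-[(tert-butyldimethylsilyl)oxy]-6-{[2-geranyl-4-methoxy-3-(methoxymethoxy)phenyl]methoxy}-4-methoxy-3-prenylphenyl}ethan-1-one | [N-]=[N+]=CC(=O)c1c(OCc2ccc(OC)c(OCOC)c2C/C=C(\C)CCC=C(C)C)cc(OC)c(CC=C(C)C)c1O[Si](C)(C)C(C)(C)C | intermediate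
17 | (2S)-5-[(tert-butyldimethylsilyl)oxy]-2-[2-geranyl-4-methoxy-3-(methoxymethoxy)phenyl]-7-methoxy-6-prenyl-2,3-dihydro-4H-chromen-4-one | COc1ccc([C@@H]2CC(=O)c3c(cc(OC)c(CC=C(C)C)c3O[Si](C)(C)C(C)(C)C)O2)c(C/C=C(\C)CCC=C(C)C)c1OCOC | intermediate
18 | (2S)-5-hydroxy-2-(2-geranyl-3-hydroxy-4-methoxyphenyl)-7-methoxy-6-prenyl-2,3-dihydro-4H-chromen-4-one | COc1ccc([C@@H]2CC(=O)c3c(cc(OC)c(CC=C(C)C)c3O)O2)c(C/C=C(\C)CCC=C(C)C)c1O | target

## Step count and risks

Total step count: 11. Longest linear sequence: 9 steps (steps 1–3 and 6–11, from 1).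

Steps most likely to fail:

1. Step 10. The carbenoid may be captured by the O1 lone pair, giving an oxonium ylide that undergoes a 1,2-benzyl shift instead of C–H insertion, or the catalyst may discriminate the two enantiotopic hydrogens poorly. The fallback closes ring C at O1–C2 by oxa-Michael addition instead; it sets out from 6 and 10 and comes back at 18.
   - Alcohol 6 is oxidised with MnO2 in CH2Cl2 to 2-geranyl-4-methoxy-3-(methoxymethoxy)benzaldehyde F1.
   - Claisen–Schmidt condensation of 10 with F1 (KOH, EtOH, rt) gives the 2'-hydroxychalcone F2, whose only free hydroxyl is the one that must become O1.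
   - F2 is cyclised by intramolecular oxa-Michael addition under a quinidine- or quinine-derived bifunctional thiourea catalyst (whichever gives the 2S sense), and the 2S-flavanone carrying the 5-O-(1,1-dimethylallyl) ether F3 is brought to enantiopurity by preparative HPLC on a chiral stationary phase.
   - Aromatic Claisen rearrangement of F3 (PhMe, 110 °C) gives the 5-hydroxy-6-prenyl flavanone 3'-MOM ether F4.
   - F4 is deprotected under the conditions of step 11 to give 18.

2. Step 11. Protic acid may add the freed phenols to the neighbouring prenyl and geranyl olefins (chroman formation), or may open the benzylic C2–O1 bond and erode the configuration. The fallback unmasks the two phenols one at a time without protic acid; it sets out from 17 and comes back at 18.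
   - The MOM group is removed with TMSOTf and 2,2'-bipyridyl in CH2Cl2 at 0 °C followed by water, giving the 5-O-TBS flavanone with free 3'-OH F5.
   - The silyl ether of F5 is cleaved with TBAF buffered with AcOH in THF at 0 °C to give 18.

3. Step 3. Bromine–lithium exchange next to the alkoxide may be incomplete, and the aryl anion or the alkoxide may attack geranyl bromide at the wrong position (SN2′ or O-allylation). The fallback reverses the polarity of the coupling; it sets out from 3 and comes back at 6.
   - Tributyl(geranyl)stannane F6 is made from 4 and Bu3SnLi.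
   - Stille coupling of F6 with aryl bromide 3 (Pd2(dba)3, P(t-Bu)3, CsF, dioxane, 80 °C) should give 6 directly, with the free alcohol tolerated.

## Further compounds

F1 | step 10 | 2-geranyl-4-methoxy-3-(methoxymethoxy)benzaldehyde | COc1ccc(C=O)c(C/C=C(\C)CCC=C(C)C)c1OCOC
F2 | step 10 | (2E)-3-[2-geranyl-4-methoxy-3-(methoxymethoxy)phenyl]-1-{2-hydroxy-4-methoxy-6-[(2-methylbut-3-en-2-yl)oxy]phenyl}prop-2-en-1-one | C=CC(C)(C)Oc1cc(OC)cc(O)c1C(=O)/C=C/c1ccc(OC)c(OCOC)c1C/C=C(\C)CCC=C(C)C
F3 | step 10 | (2S)-2-[2-geranyl-4-methoxy-3-(methoxymethoxy)phenyl]-7-methoxy-5-[(2-methylbut-3-en-2-yl)oxy]-2,3-dihydro-4H-chromen-4-one | COc1ccc([C@@H]2CC(=O)c3c(cc(OC)cc3OC(C)(C)C=C)O2)c(C/C=C(\C)CCC=C(C)C)c1OCOC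
F4 | step 10 | (2S)-2-[2-geranyl-4-methoxy-3-(methoxymethoxy)phenyl]-5-hydroxy-7-methoxy-6-prenyl-2,3-dihydro-4H-chromen-4-one | COc1ccc([C@@H]2CC(=O)c3c(cc(OC)c(CC=C(C)C)c3O)O2)c(C/C=C(\C)CCC=C(C)C)c1OCOC
F5 | step 11 | (2S)-5-[(tert-butyldimethylsilyl)oxy]-2-(2-geranyl-3-hydroxy-4-methoxyphenyl)-7-methoxy-6-prenyl-2,3-dihydro-4H-chromen-4-one | COc1ccc([C@@H]2CC(=O)c3c(cc(OC)c(CC=C(C)C)c3O[Si](C)(C)C(C)(C)C)O2)c(C/C=C(\C)CCC=C(C)C)c1O
F6 | step 3 | tributyl[(2E)-3,7-dimethylocta-2,6-dien-1-yl]stannane | CCCC[Sn](CCCC)(CCCC)C/C=C(\C)CCC=C(C)C
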